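## Retrosynthetic overview

- **Feature:** the cyclobutane bond C2–C3 joins the two ring carbons that carry the CH2NH(acyl) arms. At the ester oxidation level, with a nitrogen placed between them, each is an α-amino ester carbon. The four-membered ring is therefore a pyrrolidine-2,5-dicarboxylate without its N, and C1/C4 carry masked acetyl groups that become the 2-aminoimidazoles.
- **Disconnections:** both aminoimidazoles go back to α-aminoketone + cyanamide. Both amides go back to the diamine + 4-bromopyrrole-2-carboxylic acid. C2–C3 goes back to N2 loss from the 1,1-diazene of a pyrrolidine. The pyrrolidine goes back to a [3+2] of the glyoxylate/glycinate azomethine ylide with (E)-hex-3-ene-2,5-dione.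
- **Ring order:** pyrrolidine (temporary), then cyclobutane, then both imidazoles together at the end. The pyrrole rings are bought.
- **Safeguards:** the acetyl groups travel as dioxolanes from before the contraction until after the acylation. A free 1,4-diketone would not survive PhI(OH)OTs/NH3. Under methoxide it would also racemise through an achiral isomer. The one misplaced ester carbon is corrected by equilibration after the contraction.

Key step: step 4

Assumption: the sense of induction of the silver/bisphosphine catalyst cannot be deduced for this symmetric ylide, so the ligand enantiomer (both are commercial) is chosen to deliver the drawn series, as shown by correlation.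

## Route

Step 1
Reactants: 1 methyl glyoxylate; 2 glycine methyl ester hydrochloride
Product: 3 methyl (E)-2-[(2-methoxy-2-oxoethyl)imino]acetate
Conditions: Et3N (1.0 equiv), 4 Å MS, CH2Cl2, 0 °C → rt; filter, concentrate, use crude
Reagents that add atoms: none
Why: Imine condensation of a non-enolisable, very electrophilic aldehyde with the liberated primary amine is driven by the sieves, and the 1,3-proton shift that troubles such imines is degenerate here because both halves of 3 are identical.

Step 2
Reactants: 3 methyl (E)-2-[(2-methoxy-2-oxoethyl)imino]acetate; 4 (E)-hex-3-ene-2,5-dione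
Product: 6 dimethyl (2R,3R,4R,5S)-3,4-diacetylpyrrolidine-2,5-dicarboxylate (esters 2,5-cis; acetyls 3,4-trans), via N-silver azomethine ylide 5 (not isolated)
Conditions: AgOAc (5 mol %), DTBM-SEGPHOS (5.5 mol %, as the single enantiomer giving 6), 4 Å MS, toluene, −20 °C, slow addition of 3
Reagents that add atoms: none
Why: In this metal-catalysed asymmetric 1,3-dipolar cycloaddition of an α-imino ester, acetate deprotonates the silver-bound imine to the W-shaped ylide 5, which adds suprafacially to the E-enedione, so the esters emerge 2,5-cis and the acetyls 3,4-trans (endo and exo approaches are degenerate, one acetyl always being endo and the other exo), and the absolute configuration depends only on which enantiotopic face of the enedione the chiral bisphosphine pocket admits.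

Step 3
Reactants: 6 dimethyl (2R,3R,4R,5S)-3,4-diacetylpyrrolidine-2,5-dicarboxylate
Product: 7 dimethyl (2R,3R,4R,5S)-3,4-bis(2-methyl-1,3-dioxolan-2-yl)pyrrolidine-2,5-dicarboxylate
Conditions: TfOH (1.05 equiv), then TMSOCH2CH2OTMS (5 equiv), TMSOTf (10 mol %), CH2Cl2, −78 → −30 °C; Et3N quench
Reagents that add atoms: 1,2-bis(trimethylsilyloxy)ethane, C[Si](C)(C)OCCO[Si](C)(C)C
Why: Noyori-type ketalisation runs under aprotic, low-temperature, kinetically controlled conditions in which the ketones are not enolised, so C3 and C4 keep their configuration, prior salt formation keeps the weakly basic ring nitrogen from quenching the silyl triflate, and the masking is needed because free methyl ketones would be α-tosyloxylated by PhI(OH)OTs, condensed by ammonia (Paal–Knorr pyrrole) and enolised by methoxide in the next two steps.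

Step 4
Reactants: 7 dimethyl (2R,3R,4R,5S)-3,4-bis(2-methyl-1,3-dioxolan-2-yl)pyrrolidine-2,5-dicarboxylate
Product: 10 dimethyl (1R,2S,3R,4R)-3,4-bis(2-methyl-1,3-dioxolan-2-yl)cyclobutane-1,2-dicarboxylate (esters cis; dioxolanyl groups trans), via 1,1-diazene 8 (not isolated), via 1,4-biradical 9 (not isolated)
Conditions: PhI(OH)OTs (2.5 equiv), NH2CO2NH4 (8 equiv), CF3CH2OH, 80 °C
Reagents that add atoms: none
Why: PhI(OH)OTs and the ammonia released by the carbamate form an electrophilic iodonitrene that aminates the ring nitrogen of 7 and, after loss of PhI, leaves the 1,1-diazene 8, whose extrusion of N2 breaks both C–N bonds and gives the singlet 1,4-biradical 9 with each radical centre stabilised by its ester. The reaction type is the known iodonitrene-mediated nitrogen deletion that contracts polysubstituted pyrrolidines to cyclobutanes. The four-membered ring closes by radical–radical recombination of the two termini of the four-carbon chain (former C2 and C5), which makes the bond that will join the two CH2N-bearing carbons of sceptrin. These two carbons should keep the cis relation of 7 because the singlet pair is born in the cisoid geometry of the ring and couples faster than its C–C bonds rotate, while the two dioxolanyl-bearing carbons take no part and keep their trans (R,R) configuration. The step needs coupling to outrun β-scission of the central C3–C4 bond into two enoate molecules, and it needs nitrogen to be the only oxidisable and condensable site, which the dioxolane masking and the ammonia-buffered medium secure. Any leakage of configuration at the two ester-bearing carbons is harmless, because step 5 equilibrates exactly these two centres.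

Step 5
Reactants: 10 dimethyl (1R,2S,3R,4R)-3,4-bis(2-methyl-1,3-dioxolan-2-yl)cyclobutane-1,2-dicarboxylate
Product: 11 dimethyl (1S,2S,3R,4R)-3,4-bis(2-methyl-1,3-dioxolan-2-yl)cyclobutane-1,2-dicarboxylate (all-trans)
Conditions: NaOMe (30 mol %), MeOH, 60 °C
Reagents that add atoms: none
Why: In this thermodynamic epimerisation through the ester enolate only C1 and C2 carry acidic hydrogens, the trans dioxolanyl pair at C3/C4 is inert and anchors the absolute configuration (and offers no stabilised carbanion for a retro-Michael ring opening), and the only isomer free of cis-1,2 contacts is the all-trans diester reached by inversion at C1.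

Step 6
Reactants: 11 dimethyl (1S,2S,3R,4R)-3,4-bis(2-methyl-1,3-dioxolan-2-yl)cyclobutane-1,2-dicarboxylate
Product: 12 [(1R,2R,3S,4S)-3,4-bis(2-methyl-1,3-dioxolan-2-yl)cyclobutane-1,2-diyl]dimethanol
Conditions: LiAlH4, THF, 0 °C → rt; H2O/aq NaOH work-up
Reagents that add atoms: none
Why: Hydride reduction of both esters to primary alcohols leaves the ketals and all four ring stereocentres untouched (the descriptors change only through CIP priorities).

Step 7
Reactants: 12 [(1R,2R,3S,4S)-3,4-bis(2-methyl-1,3-dioxolan-2-yl)cyclobutane-1,2-diyl]dimethanol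
Product: 13 [(1R,2R,3S,4S)-3,4-bis(2-methyl-1,3-dioxolan-2-yl)cyclobutane-1,2-diyl]bis(methylene) dimethanesulfonate
Conditions: MsCl (2.4 equiv), Et3N (3 equiv), CH2Cl2, 0 °C
Reagents that add atoms: methanesulfonyl chloride, CS(=O)(=O)Cl
Why: Sulfonylation of two primary alcohols is routine, and the trans relation of the arms prevents cyclic ether formation because a trans-fused 3-oxabicyclo[3.2.0]heptane is too strained.

Step 8
Reactants: 13 [(1R,2R,3S,4S)-3,4-bis(2-methyl-1,3-dioxolan-2-yl)cyclobutane-1,2-diyl]bis(methylene) dimethanesulfonate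
Product: 14 (1R,2R,3S,4S)-1,2-bis(azidomethyl)-3,4-bis(2-methyl-1,3-dioxolan-2-yl)cyclobutane
Conditions: NaN3 (4 equiv), DMF, 80 °C
Reagents that add atoms: sodium azide, [N-]=[N+]=[N-].[Na+]
Why: Double SN2 displacement takes place at primary exocyclic carbons, so no ring stereocentre is involved.

Step 9
Reactants: 14 (1R,2R,3S,4S)-1,2-bis(azidomethyl)-3,4-bis(2-methyl-1,3-dioxolan-2-yl)cyclobutane
Product: 15 [(1R,2R,3S,4S)-3,4-bis(2-methyl-1,3-dioxolan-2-yl)cyclobutane-1,2-diyl]dimethanamine
Conditions: H2 (1 atm), 10% Pd/C, MeOH, rt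
Reagents that add atoms: none
Why: Catalytic hydrogenation of alkyl azides to primary amines is clean here because it is placed before any aryl bromide enters the molecule.

Step 10
Reactants: 15 [(1R,2R,3S,4S)-3,4-bis(2-methyl-1,3-dioxolan-2-yl)cyclobutane-1,2-diyl]dimethanamine; 16 4-bromo-1H-pyrrole-2-carboxylic acid
Product: 17 N,N'-{[(1R,2R,3S,4S)-3,4-bis(2-methyl-1,3-dioxolan-2-yl)cyclobutane-1,2-diyl]bis(methylene)}bis(4-bromo-1H-pyrrole-2-carboxamide)
Conditions: 16 (2.2 equiv), EDC·HCl, HOBt, iPr2NEt, DMF, rt
Reagents that add atoms: none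
Why: In this carbodiimide/HOBt amide coupling the two primary amines are far more nucleophilic than the pyrrole N–H, so only the two carboxamides should form.

Step 11
Reactants: 17 N,N'-{[(1R,2R,3S,4S)-3,4-bis(2-methyl-1,3-dioxolan-2-yl)cyclobutane-1,2-diyl]bis(methylene)}bis(4-bromo-1H-pyrrole-2-carboxamide)
Product: 18 N,N'-{[(1R,2R,3S,4S)-3,4-diacetylcyclobutane-1,2-diyl]bis(methylene)}bis(4-bromo-1H-pyrrole-2-carboxamide)
Conditions: 2 M aq HCl, THF, 40 °C
Reagents that add atoms: water, O
Why: Acid hydrolysis of the dioxolanes spares the acylpyrrole amides, and enolisation of the released ketones cannot harm the configuration because each acetyl-bearing carbon already sits trans to both neighbours, one of which is a fixed, non-epimerisable centre.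

Step 12
Reactants: 18 N,N'-{[(1R,2R,3S,4S)-3,4-diacetylcyclobutane-1,2-diyl]bis(methylene)}bis(4-bromo-1H-pyrrole-2-carboxamide)
Product: 19 N,N'-{[(1R,2R,3S,4S)-3,4-bis(chloroacetyl)cyclobutane-1,2-diyl]bis(methylene)}bis(4-bromo-1H-pyrrole-2-carboxamide)
Conditions: BnNMe3ICl2 (4.4 equiv), THF, 60 °C
Reagents that add atoms: benzyltrimethylammonium dichloroiodate, C[N+](C)(C)Cc1ccccc1.Cl[I-]Cl
Why: α-Chlorination of a methyl ketone through its enol with a dichloroiodate salt should occur at CH3, because the alternative enol would place an exocyclic C=C on the hindered cyclobutane, and the pyrroles are deactivated by their acyl and bromo substituents.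

Step 13
Reactants: 19 N,N'-{[(1R,2R,3S,4S)-3,4-bis(chloroacetyl)cyclobutane-1,2-diyl]bis(methylene)}bis(4-bromo-1H-pyrrole-2-carboxamide)
Product: 21 N,N'-{[(1R,2R,3S,4S)-3,4-bis(aminoacetyl)cyclobutane-1,2-diyl]bis(methylene)}bis(4-bromo-1H-pyrrole-2-carboxamide) dihydrochloride, via bis(diformylamino) diketone 20 (not isolated)
Conditions: NaN(CHO)2 (2.5 equiv), MeCN, 35 °C; then HCl, MeOH, rt
Reagents that add atoms: sodium diformylamide, O=C[N-]C=O.[Na+]; hydrogen chloride, Cl
Why: Gabriel-type SN2 substitution of the activated α-chloroketones followed by acid methanolysis of the formyl groups delivers the α-aminoketones without any reduction (so the C–Br bonds are safe) and directly as hydrochlorides, which prevents self-condensation to dihydropyrazines.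

Step 14
Reactants: 21 N,N'-{[(1R,2R,3S,4S)-3,4-bis(aminoacetyl)cyclobutane-1,2-diyl]bis(methylene)}bis(4-bromo-1H-pyrrole-2-carboxamide) dihydrochloride
Product: 22 sceptrin
Conditions: H2NCN (excess), H2O, pH 4.5, 95 °C; then aq NaOH to pH 10.5
Reagents that add atoms: cyanamide, NC#N
Why: In this Marckwald-type 2-aminoimidazole synthesis each amine adds to cyanamide to give a guanidine that cyclises onto the adjacent ketone and dehydrates, and the ring carbons next to the ketones stay trans because that arrangement is both the starting and the thermodynamically preferred one.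

## Compound list

1 | methyl glyoxylate | COC(=O)C=O | starting material
2 | glycine methyl ester hydrochloride | COC(=O)CN.Cl | starting material
3 | methyl (E)-2-[(2-methoxy-2-oxoethyl)imino]acetate | COC(=O)/C=N/CC(=O)OC | intermediate
4 | (E)-hex-3-ene-2,5-dione | CC(=O)/C=C/C(C)=O | starting material
5 | N-silver azomethine ylide of 3 (2-azaallyl anion, phosphine omitted) | COC(=O)C=N[CH-]C(=O)OC.[Ag+] | intermediate
6 | dimethyl (2R,3R,4R,5S)-3,4-diacetylpyrrolidine-2,5-dicarboxylate (esters cis, acetyls trans, C5 ester cis to C4 acetyl) | CC(=O)[C@H]1[C@@H](C(=O)OC)N[C@@H](C(=O)OC)[C@@H]1C(C)=O | intermediate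
7 | dimethyl (2R,3R,4R,5S)-3,4-bis(2-methyl-1,3-dioxolan-2-yl)pyrrolidine-2,5-dicarboxylate | CC1(OCCO1)[C@H]2[C@@H](C(=O)OC)N[C@@H](C(=O)OC)[C@@H]2C1(C)OCCO1 | intermediate
8 | 1,1-diazene (isodiazene) of 7 | CC1(OCCO1)[C@H]2[C@@H](C(=O)OC)[N+](=[N-])[C@@H](C(=O)OC)[C@@H]2C1(C)OCCO1 | intermediate
9 | singlet 1,4-biradical, dimethyl 3,4-bis(2-methyl-1,3-dioxolan-2-yl)hexanedioate-2,5-diyl (C3 and C4 as in 7) | CC1(OCCO1)[C@@H]([CH]C(=O)OC)[C@H]([CH]C(=O)OC)C1(C)OCCO1 | intermediate
10 | dimethyl (1R,2S,3R,4R)-3,4-bis(2-methyl-1,3-dioxolan-2-yl)cyclobutane-1,2-dicarboxylate (esters cis, dioxolanyl groups trans) | CC1(OCCO1)[C@H]2[C@@H](C(=O)OC)[C@@H](C(=O)OC)[C@@H]2C1(C)OCCO1 | intermediate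
11 | dimethyl (1S,2S,3R,4R)-3,4-bis(2-methyl-1,3-dioxolan-2-yl)cyclobutane-1,2-dicarboxylate (all-trans) | CC1(OCCO1)[C@H]2[C@H](C(=O)OC)[C@@H](C(=O)OC)[C@@H]2C1(C)OCCO1 | intermediate
12 | [(1R,2R,3S,4S)-3,4-bis(2-methyl-1,3-dioxolan-2-yl)cyclobutane-1,2-diyl]dimethanol | CC1(OCCO1)[C@H]2[C@H](CO)[C@@H](CO)[C@@H]2C1(C)OCCO1 | intermediate
13 | [(1R,2R,3S,4S)-3,4-bis(2-methyl-1,3-dioxolan-2-yl)cyclobutane-1,2-diyl]bis(methylene) dimethanesulfonate | CC1(OCCO1)[C@H]2[C@H](COS(C)(=O)=O)[C@@H](COS(C)(=O)=O)[C@@H]2C1(C)OCCO1 | intermediate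
14 | (1R,2R,3S,4S)-1,2-bis(azidomethyl)-3,4-bis(2-methyl-1,3-dioxolan-2-yl)cyclobutane | CC1(OCCO1)[C@H]2[C@H](CN=[N+]=[N-])[C@@H](CN=[N+]=[N-])[C@@H]2C1(C)OCCO1 | intermediate
15 | [(1R,2R,3S,4S)-3,4-bis(2-methyl-1,3-dioxolan-2-yl)cyclobutane-1,2-diyl]dimethanamine | CC1(OCCO1)[C@H]2[C@H](CN)[C@@H](CN)[C@@H]2C1(C)OCCO1 | intermediate
16 | 4-bromo-1H-pyrrole-2-carboxylic acid | OC(=O)c1cc(Br)c[nH]1 | starting material
17 | N,N'-{[(1R,2R,3S,4S)-3,4-bis(2-methyl-1,3-dioxolan-2-yl)cyclobutane-1,2-diyl]bis(methylene)}bis(4-bromo-1H-pyrrole-2-carboxamide) | CC1(OCCO1)[C@H]2[C@H](CNC(=O)c3cc(Br)c[nH]3)[C@@H](CNC(=O)c3cc(Br)c[nH]3)[C@@H]2C1(C)OCCO1 | intermediate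
18 | N,N'-{[(1R,2R,3S,4S)-3,4-diacetylcyclobutane-1,2-diyl]bis(methylene)}bis(4-bromo-1H-pyrrole-2-carboxamide) | CC(=O)[C@H]1[C@H](CNC(=O)c2cc(Br)c[nH]2)[C@@H](CNC(=O)c2cc(Br)c[nH]2)[C@@H]1C(C)=O | intermediate
19 | N,N'-{[(1R,2R,3S,4S)-3,4-bis(chloroacetyl)cyclobutane-1,2-diyl]bis(methylene)}bis(4-bromo-1H-pyrrole-2-carboxamide) | ClCC(=O)[C@H]1[C@H](CNC(=O)c2cc(Br)c[nH]2)[C@@H](CNC(=O)c2cc(Br)c[nH]2)[C@@H]1C(=O)CCl | intermediate
20 | N,N'-{[(1R,2R,3S,4S)-3,4-bis[(diformylamino)acetyl]cyclobutane-1,2-diyl]bis(methylene)}bis(4-bromo-1H-pyrrole-2-carboxamide) | O=CN(C=O)CC(=O)[C@H]1[C@H](CNC(=O)c2cc(Br)c[nH]2)[C@@H](CNC(=O)c2cc(Br)c[nH]2)[C@@H]1C(=O)CN(C=O)C=O | intermediate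
21 | N,N'-{[(1R,2R,3S,4S)-3,4-bis(aminoacetyl)cyclobutane-1,2-diyl]bis(methylene)}bis(4-bromo-1H-pyrrole-2-carboxamide) dihydrochloride | NCC(=O)[C@H]1[C@H](CNC(=O)c2cc(Br)c[nH]2)[C@@H](CNC(=O)c2cc(Br)c[nH]2)[C@@H]1C(=O)CN.Cl.Cl | intermediate
22 | sceptrin, N,N'-{[(1R,2R,3S,4S)-3,4-bis(2-amino-1H-imidazol-5-yl)cyclobutane-1,2-diyl]bis(methylene)}bis(4-bromo-1H-pyrrole-2-carboxamide) | Nc1ncc([C@H]2[C@H](CNC(=O)c3cc(Br)c[nH]3)[C@@H](CNC(=O)c3cc(Br)c[nH]3)[C@@H]2c2cnc(N)[nH]2)[nH]1 | target

## Step count and risks

Total step count: 14. Longest linear sequence: 14 steps (1/2 → 22).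

**Step 4 (ring contraction).**
- Electrophilic amination may be slow at a hindered nitrogen flanked by two esters.
- The α-amino ester may be dehydrogenated instead.
- At 80 °C the biradical may cleave its central bond faster than it couples.
- Hot fluoroalcohol with ammonia may erode the dioxolanes or ammonolyse the esters.

Fallback: the same diazene is reached from 7 by known stepwise N-amination and is released cold. Nitrosation of 7 (t-BuONO, CH2Cl2, rt) should give the N-nitrosopyrrolidine F1. Zinc in AcOH/MeOH at 0 °C should reduce it to the N-aminopyrrolidine F2. Oxidation of F2 with PhI(OAc)2 in CH2Cl2 at −20 °C generates 8, which loses N2 and closes to 10, where the route is rejoined. Nitrosation does not depend on a strongly nucleophilic amine, the low temperature favours coupling over scission, and neither ammonia nor hot solvent is present.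

**Step 2 (asymmetric cycloaddition).**
- The ylide is symmetric, so the catalyst must distinguish the two enantiotopic faces of the enedione rather than the faces of the dipole, and this discrimination may be poor.
- Self-cycloaddition of the electrophilic imine and aza-Michael addition of the product to the enedione may also compete.

Fallback: absolute control is moved from catalysis to resolution. From 3 and 4, the cycloaddition with achiral AgOAc/PPh3 (Et3N, toluene, rt) should give 6 together with the enantiomeric pyrrolidine F3. Step 3 applied to this mixture gives 7 together with the enantiomeric bis-dioxolane F4. These configurationally stable amines are separated by preparative chromatography on a chiral stationary phase, and the route is rejoined at 7.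

**Step 3 (ketalisation of the amino diketone).**
- The ring nitrogen may sequester the acid catalyst.
- Acid-induced enolisation toward C3/C4 would pass through an achiral 3,4-cis isomer and erode both the relative and the absolute configuration.
- The 1,4-diketone may dehydrate to a furan.

Fallback: the nitrogen is switched off first. From 6, CbzCl/NaHCO3 (CH2Cl2/H2O) should give the N-Cbz diketone F5. Ketalisation with TMSOCH2CH2OTMS and truly catalytic TMSOTf at −78 °C should give the N-Cbz bis-dioxolane F6. Hydrogenolysis (H2, 10% Pd/C, EtOAc) returns the free amine 7, where the route is rejoined.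

## Further compounds

F1 | step 4 | dimethyl (2R,3R,4R,5S)-3,4-bis(2-methyl-1,3-dioxolan-2-yl)-1-nitrosopyrrolidine-2,5-dicarboxylate | CC1(OCCO1)[C@H]2[C@@H](C(=O)OC)N(N=O)[C@@H](C(=O)OC)[C@@H]2C1(C)OCCO1
F2 | step 4 | dimethyl (2R,3R,4R,5S)-1-amino-3,4-bis(2-methyl-1,3-dioxolan-2-yl)pyrrolidine-2,5-dicarboxylate | CC1(OCCO1)[C@H]2[C@@H](C(=O)OC)N(N)[C@@H](C(=O)OC)[C@@H]2C1(C)OCCO1
F3 | step 2 | dimethyl (2S,3S,4S,5R)-3,4-diacetylpyrrolidine-2,5-dicarboxylate (enantiomer of 6) | CC(=O)[C@@H]1[C@H](C(=O)OC)N[C@H](C(=O)OC)[C@H]1C(C)=O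
F4 | step 2 | dimethyl (2S,3S,4S,5R)-3,4-bis(2-methyl-1,3-dioxolan-2-yl)pyrrolidine-2,5-dicarboxylate (enantiomer of 7) | CC1(OCCO1)[C@@H]2[C@H](C(=O)OC)N[C@H](C(=O)OC)[C@H]2C1(C)OCCO1
F5 | step 3 | 1-benzyl 2,5-dimethyl (2R,3R,4R,5S)-3,4-diacetylpyrrolidine-1,2,5-tricarboxylate | CC(=O)[C@H]1[C@@H](C(=O)OC)N(C(=O)OCc2ccccc2)[C@@H](C(=O)OC)[C@@H]1C(C)=O
F6 | step 3 | 1-benzyl 2,5-dimethyl (2R,3R,4R,5S)-3,4-bis(2-methyl-1,3-dioxolan-2-yl)pyrrolidine-1,2,5-tricarboxylate | CC1(OCCO1)[C@H]2[C@@H](C(=O)OC)N(C(=O)OCc3ccccc3)[C@@H](C(=O)OC)[C@@H]2C1(C)OCCO1
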